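Retrosynthesis: the two N–H groups are masked as N‑tosyl. In each pyrrole ring N1–C2 and C2–C3 are then cut together, which removes C2 and its bromine as a CHBr unit. The C3–C3' bond is cut last.
Enabling feature: C3 and C3' are bonded directly to each other. Each is attached at C3a to a benzene ring whose neighbouring carbon C7a carries N1. The target without C2 and C2' is therefore a 2,2'‑diamino‑5,5'‑dibromobenzil whose two carbonyl carbons are C3 and C3'.
Forward: both benzene rings and both C5 bromines come with 2‑amino‑5‑bromobenzaldehyde. N‑tosylation, reductive dimerisation (C3–C3') and oxidation of the diol give the diketone.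
Both pyrrole rings then close in one telescoped operation with LiCHBr2 (carbonyl addition, N‑alkylation, dehydration), and mild base removes the tosyl groups.
Stereochemistry: the target has no stereocentre. Every carbinol or CHBr centre made on the way is erased by oxidation or aromatisation.

Key step: step 4

Assumption: the target is drawn without a descriptor for the C3–C3' axis, so no control of axial configuration is attempted.

Step 1
Reactants: 1 2‑amino‑5‑bromobenzaldehyde; 2 4‑toluenesulfonyl chloride
Product: 3 N‑(4‑bromo‑2‑formylphenyl)‑4‑methylbenzenesulfonamide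
Conditions: TsCl, pyridine, CH2Cl2, 0 °C to rt
Reagents that add atoms: 4‑toluenesulfonyl chloride (2), Cc1ccc(cc1)S(Cl)(=O)=O
Why: N‑sulfonylation of an aniline with a sulfonyl chloride in pyridine is routine, and the ortho‑formyl group lowers the nucleophilicity of nitrogen enough for the reaction to stop at the monosulfonamide, which can no longer self‑condense as 1 does.

Step 2
Reactants: 3 N‑(4‑bromo‑2‑formylphenyl)‑4‑methylbenzenesulfonamide (two molecules)
Product: 4 N,N'‑[(1,2‑dihydroxyethane‑1,2‑diyl)bis(4‑bromo‑2,1‑phenylene)]bis(4‑methylbenzenesulfonamide), dl/meso mixture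
Conditions: SmI2 (0.1 M in THF), THF, 0 °C to rt; dilute aq. HCl
Reagents that add atoms: none
Why: In the SmI2 pinacol coupling aryl aldehyde ketyls dimerise faster than they take up a second electron, aryl bromides and arenesulfonamides are inert to SmI2 in plain THF, and the two new carbinol centres need no control because both are oxidised in step 3.

Step 3
Reactants: 4 the diol from step 2
Product: 5 N,N'‑[oxalylbis(4‑bromo‑2,1‑phenylene)]bis(4‑methylbenzenesulfonamide)
Conditions: IBX (3 equiv), DMSO, rt
Reagents that add atoms: none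
Why: IBX oxidation of a 1,2‑diol stops at the 1,2‑diketone without glycol cleavage, the neutral medium keeps the sulfonamide nitrogens un‑ionised, and any ring–chain equilibrium of 5 with the hemiaminal formed by a sulfonamide nitrogen and the distal carbonyl is harmless because deprotonation in step 4 reopens it to the far more stable sulfonamide anion.

Step 4
Reactants: 5 N,N'‑[oxalylbis(4‑bromo‑2,1‑phenylene)]bis(4‑methylbenzenesulfonamide); 6 dibromomethane
Product: 9 2,2',5,5'‑tetrabromo‑1,1'‑ditosyl‑3,3'‑biindole, via bis‑dibromomethyl diol 7 (not isolated), via bis‑bromohydroxyindoline 8 (not isolated)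
Conditions: a) CH2Br2 (7 equiv), LiN(iPr)2 (6 equiv), THF, −90 °C, then 5, −90 to −78 °C, AcOH at −78 °C, aqueous wash, evaporation of CH2Br2; b) crude, Cs2CO3, MeCN, 0 to 40 °C; c) same flask, Et3N, MsCl, 0 °C to rt
Reagents that add atoms: dibromomethane (6), BrCBr
Why: Proposed new method: LiCHBr2 first deprotonates both sulfonamides and then adds to the two non‑enolisable ketone carbons (forming C2–C3 and C2'–C3'), and AcOH at −78 °C fixes the adduct as the neutral diol 7 before a lithium alkoxide can close to a bromoepoxide. Cs2CO3 then ionises only the N–H groups, which are far more acidic than the tertiary alcohols, and each nitrogen displaces one of the two geminal bromides next to it in a 5‑exo‑tet closure (N1–C2 in one pyrrole ring, N1'–C2' in the other), attack on the remote CHBr2 group being a slower 6‑exo‑tet process. Sulfene from MsCl and Et3N sulfonylates each C3 hydroxyl of 8 and the amine removes the C2 proton, acidified by bromine and the sulfonylated nitrogen, so that two eliminations deliver two aromatic pyrrole rings. The nearest precedents are sulfur‑ylide annulations that turn ortho‑sulfonamido aryl ketones into indoles by one‑carbon insertion, the 1,2‑addition of dihalomethyllithium reagents to ketones, and the base‑induced closure of ortho‑(2,2‑dibromovinyl)sulfonanilides to 2‑bromoindoles, but a bromocarbenoid has not served as the one‑carbon partner and the sequence has not been run twice on a benzil. The four stereocentres of 8 (C2, C3, C2', C3') arise without control and all vanish on aromatisation, so no diastereomer has to be selected. The step needs nitrogen to outcompete oxygen as nucleophile and proton loss to outcompete migration or epoxide closure across C3–C3', which the acidity gap, sulfonylation of both hydroxyls by excess MsCl and the gain of two aromatic rings should secure.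

Step 5
Reactants: 9 2,2',5,5'‑tetrabromo‑1,1'‑ditosyl‑3,3'‑biindole
Product: 10 rivularin‑c (2,2',5,5'‑tetrabromo‑1H,1'H‑3,3'‑biindole)
Conditions: Cs2CO3, THF–MeOH (2:1), rt, dark; aq. NH4Cl
Reagents that add atoms: none
Why: Base‑mediated methanolysis of an N‑sulfonylindole (methoxide attacks sulfur and the indolide leaves) is a standard mild detosylation that electron‑withdrawing bromines accelerate and that, having neither reductant nor transition metal, should leave all four C–Br bonds intact.

Compound list
1 | 2‑amino‑5‑bromobenzaldehyde | Nc1ccc(Br)cc1C=O | starting material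
2 | 4‑toluenesulfonyl chloride | Cc1ccc(cc1)S(Cl)(=O)=O | starting material
3 | N‑(4‑bromo‑2‑formylphenyl)‑4‑methylbenzenesulfonamide | Cc1ccc(cc1)S(=O)(=O)Nc1ccc(Br)cc1C=O | intermediate
4 | N,N'‑[(1,2‑dihydroxyethane‑1,2‑diyl)bis(4‑bromo‑2,1‑phenylene)]bis(4‑methylbenzenesulfonamide), dl/meso mixture | OC(c1cc(Br)ccc1NS(=O)(=O)c1ccc(C)cc1)C(O)c1cc(Br)ccc1NS(=O)(=O)c1ccc(C)cc1 | intermediate
5 | N,N'‑[oxalylbis(4‑bromo‑2,1‑phenylene)]bis(4‑methylbenzenesulfonamide) | O=C(c1cc(Br)ccc1NS(=O)(=O)c1ccc(C)cc1)C(=O)c1cc(Br)ccc1NS(=O)(=O)c1ccc(C)cc1 | intermediate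
6 | dibromomethane | BrCBr | starting material
7 | N,N'‑[(1,1,4,4‑tetrabromo‑2,3‑dihydroxybutane‑2,3‑diyl)bis(4‑bromo‑2,1‑phenylene)]bis(4‑methylbenzenesulfonamide), diastereomer mixture, not isolated | OC(C(Br)Br)(c1cc(Br)ccc1NS(=O)(=O)c1ccc(C)cc1)C(O)(C(Br)Br)c1cc(Br)ccc1NS(=O)(=O)c1ccc(C)cc1 | intermediate
8 | 2,2',5,5'‑tetrabromo‑1,1'‑ditosyl‑2,2',3,3'‑tetrahydro‑1H,1'H‑[3,3'‑biindole]‑3,3'‑diol, diastereomer mixture, not isolated | Cc1ccc(cc1)S(=O)(=O)N1C(Br)C(O)(c2cc(Br)ccc21)C1(O)C(Br)N(S(=O)(=O)c2ccc(C)cc2)c2ccc(Br)cc21 | intermediate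
9 | 2,2',5,5'‑tetrabromo‑1,1'‑ditosyl‑3,3'‑biindole | Cc1ccc(cc1)S(=O)(=O)n1c(Br)c(-c2c(Br)n(S(=O)(=O)c3ccc(C)cc3)c3ccc(Br)cc23)c2cc(Br)ccc21 | intermediate
10 | rivularin‑c, 2,2',5,5'‑tetrabromo‑1H,1'H‑3,3'‑biindole | Brc1ccc2[nH]c(Br)c(-c3c(Br)[nH]c4ccc(Br)cc34)c2c1 | target

Total step count: 5. Longest linear sequence: 5 steps (1 to 10).

Steps most likely to fail

1. Step 4.
- Risks: The second carbenoid addition to the crowded α‑oxido ketone may stall while LiCHBr2 decays. Oxygen may displace bromide in place of nitrogen, which leads through bromoepoxide rearrangement to loss of the C2 bromine. Ionisation at C3 may trigger migration or epoxide closure across C3–C3' before the C2 proton is lost.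
- Fallback with known chemistry, from 5 back to 9: the one‑carbon unit is delivered without bromine and the halogen is added afterwards. Diketone 5 is treated with excess dimethylsulfonium methylide (Me3SI, NaH, DMSO–THF, 0 °C to rt), the established sulfur‑ylide [4+1] annulation of ortho‑sulfonamido aryl ketones. This should give 5,5'‑dibromo‑1,1'‑ditosyl‑2,2',3,3'‑tetrahydro‑1H,1'H‑[3,3'‑biindole]‑3,3'‑diol F1. Catalytic TsOH in warm toluene dehydrates it to 5,5'‑dibromo‑1,1'‑ditosyl‑3,3'‑biindole F2. Sulfonyl‑directed C2 lithiation with LiN(iPr)2 (THF, −78 °C, a base that leaves the aryl bromides alone) gives 5,5'‑dibromo‑2,2'‑dilithio‑1,1'‑ditosyl‑3,3'‑biindole F3. 1,2‑Dibromo‑1,1,2,2‑tetrachloroethane as electrophilic bromine donor then converts it into 9.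

2. Step 2.
- Risks: The acidic N–H next to the carbonyl may protonate the ketyl, so that a second electron transfer and simple reduction to the benzylic alcohol compete with dimerisation. Chelation of trivalent samarium by the sulfonamide may slow the coupling.
- Fallback, from 2 back to 5, bypassing steps 2 and 3: the diketone is built at its final oxidation level from an aryl nucleophile and an oxalyl dication equivalent. Commercial 4‑bromo‑2‑iodoaniline (Nc1ccc(Br)cc1I) is tosylated with 2 in pyridine to N‑(4‑bromo‑2‑iodophenyl)‑4‑methylbenzenesulfonamide F4. MeMgCl removes the N–H proton, and iPrMgCl·LiCl (THF, −20 °C) exchanges the iodine, which reacts far faster than the bromine, to give the N,C‑bis(chloromagnesio) derivative of N‑(4‑bromophenyl)‑4‑methylbenzenesulfonamide F5. Half an equivalent of 1,4‑dimethylpiperazine‑2,3‑dione (CN1CCN(C)C(=O)C1=O) takes up two aryl groups, a known synthesis of symmetrical α‑diones, and aqueous HCl releases 5.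

3. Step 5.
- Risks: Methoxide may attack C2 in place of sulfur. The sulfonate ester formed may methylate the indolide nitrogen. The N–H 2‑bromoindole may degrade on prolonged contact with base, light or acid during work‑up.
- Fallback, from 5 back to 10: the C2 bromines are introduced only after the nitrogens are free. Diketone 5 is taken through F1 to F2 as described under the first fallback. F2, which has no labile C2–Br bond, is detosylated (Cs2CO3, THF–MeOH, rt to 50 °C) to 5,5'‑dibromo‑1H,1'H‑3,3'‑biindole F6. Two equivalents of NBS (THF, −78 to 0 °C) then brominate the only free pyrrole positions, C2 and C2', by the usual electrophilic substitution of 3‑substituted indoles, giving 10 directly under neutral conditions.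

Further compounds
F1 | step 4 | 5,5'‑dibromo‑1,1'‑ditosyl‑2,2',3,3'‑tetrahydro‑1H,1'H‑[3,3'‑biindole]‑3,3'‑diol (diastereomer mixture) | Cc1ccc(cc1)S(=O)(=O)N1CC(O)(c2cc(Br)ccc21)C1(O)CN(S(=O)(=O)c2ccc(C)cc2)c2ccc(Br)cc21
F2 | step 4 | 5,5'‑dibromo‑1,1'‑ditosyl‑3,3'‑biindole | Cc1ccc(cc1)S(=O)(=O)n1cc(-c2cn(S(=O)(=O)c3ccc(C)cc3)c3ccc(Br)cc23)c2cc(Br)ccc21
F3 | step 4 | 5,5'‑dibromo‑2,2'‑dilithio‑1,1'‑ditosyl‑3,3'‑biindole | Cc1ccc(cc1)S(=O)(=O)n1c([Li])c(-c2c([Li])n(S(=O)(=O)c3ccc(C)cc3)c3ccc(Br)cc23)c2cc(Br)ccc21
F4 | step 2 | N‑(4‑bromo‑2‑iodophenyl)‑4‑methylbenzenesulfonamide | Cc1ccc(cc1)S(=O)(=O)Nc1ccc(Br)cc1I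
F5 | step 2 | N,C‑bis(chloromagnesio) derivative of N‑(4‑bromophenyl)‑4‑methylbenzenesulfonamide (magnesium on nitrogen and on the ortho carbon) | Cc1ccc(cc1)S(=O)(=O)N([Mg]Cl)c1ccc(Br)cc1[Mg]Cl
F6 | step 5 | 5,5'‑dibromo‑1H,1'H‑3,3'‑biindole | Brc1ccc2[nH]cc(-c3c[nH]c4ccc(Br)cc34)c2c1
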